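The runs were computed for an exercise, and the scatter is random.

| flask | substrate | reagent | remark | time |
|---|---|---|---|---|
| Monday's | 0.050 M | 0.18 M | run made earlier |  |
| zeta | 0.050 M | 0.0750 M |  | 50 min |
| alpha | 0.050 M | 0.110 M |  | 50 min |
| delta | 0.050 M | 0.170 M |  | 50 min |

Monday's run (percent of the substrate charged)

| time / min | target / % | substrate / % |
|---|---|---|
| 4.00 | 34.8 | 20.2 |
| 12.0 | 45.5 | 2.6 |
| 25.0 | 47.3 | 0.5 |
| 40.0 | 47.1 | 0 |

(readings scatter by 0.5 percentage points)

- percentages count the substrate that a species holds: one side product B counts as two
- the earlier runs were read with a standard deviation of 0.5 percentage points

1. which of the two there is more of at the end, counted by the substrate in each, zeta (target / side product B)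
2. which of the two there is more of at the end, counted by the substrate in each, alpha (target / side product B)
3. which of the two there is more of at the end, counted by the substrate in each, delta (target / side product B)
4. how much target is there at the end, in percent of the substrate charged: zeta
5. how much target is there at the end, in percent of the substrate charged: alpha
6. how much target is there at the end, in percent of the substrate charged: delta

- If I want the end target of zeta, alpha and delta from Monday's run, I will try to get by with two rates at a single substrate level: the making of target and the loss of substrate to everything else.
- Monday's run shows that these two differ in order: target took 43.6% of the substrate consumed up to 4.00 min, but 60.8% of that consumed between then and 12.0 min, a larger share at lower [substrate], so the loss falls more steeply with [substrate] than the making of target does.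
- I therefore replace the curve by its mean: averaged over the substrate consumed, not over the clock, [substrate] stands at half the charge, and I read the end of Monday's run as the split at that level, so target over the rest, my selectivity factor, is 0.890.
- To check the error, I scale this factor inversely with [substrate] and get target shares of 42.6% and 79.6% at the mean levels of those two windows; the first stands close to its reading, but the second is too high, and that window consumed just 18 points.
- I take the factor as proportional to [reagent] at its charge, a pseudo-first-order view, and the target share as factor over factor plus one, which gives zeta 0.371 and 27.1%, alpha 0.544 and 35.2%, and delta 0.841 and 45.7%, so even in delta the rest taken together, not side product B by itself, exceeds target.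
- The forecast, by its own reckoning, says 27.5%, 36% and 46%, with side product B ahead in zeta, alpha and delta alike, and it states its ground plainly: “I take target formation as first order in reagent”.
- The flasks give target 27.6% in zeta, 35.5% in alpha and 45.5% in delta; side product B leads in zeta and alpha, but delta holds 45.5% target against 38.0% side product B, with side product A at 12.2% and side product C at 3.72% beside them.

    substrate + reagent → target (k = 1.14 /M/min)
    substrate → side product A (k = 0.0456 /min)
    2 substrate → side product B (k = 3.36 /M/min)
    substrate + target → side product C (k = 0.581 /M/min)
    target → over-reaction product (k = 3.15 × 10⁻⁴ /min)

- A neighbour of zeta charged with 0.030 M of reagent, 0.600 equiv, has a factor of 0.148 by the same reckoning, so I expect 12.9% target; that flask gives 13.5% target and 61.2% side product B.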